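The rate constants are not read here: a count of turnovers, taken from what leaves the readings in Tuesday's run, stands in their place.

| flask | substrate | coupling partner | remark | time |
|---|---|---|---|---|
| Tuesday's | 0.80 M | 0.36 M | run made earlier |  |
| Monday's | 0.80 M | 1.4 M | run made earlier |  |
| flask | 0.80 M | 0.720 M |  | 10 d |

| run | time / d | substrate / % | mono adduct / % | other mono adduct / % |
|---|---|---|---|---|
| Tuesday's | 0.833 | 56.1 | 21.7 | 0.1 |
| Tuesday's | 1.67 | 42.8 | 16.5 | 1.2 |
| Tuesday's | 4.00 | 36.4 | 6.2 | 1.2 |
| Tuesday's | 10.0 | 30.6 | 2.3 | 0 |
| Monday's | 0.833 | 6.5 | 31.2 | 0 |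
| Monday's | 1.67 | 1.4 | 18.7 | 0 |
| Monday's | 4.00 | 0.6 | 8.9 | 0 |
| Monday's | 10.0 | 0.1 | 3.6 | 0.7 |

(standard deviation of a reading: 1 percentage point)

- substrate at 10 d, in percent of the substrate charged
- mono adduct at 10 d, in percent of the substrate charged
- other mono adduct at 10 d, in percent of the substrate charged
- bis adduct at 10 d, in percent of the substrate charged

- what was read earlier has a scatter of 1 percentage point, one standard deviation

In Tuesday's run at 10.0 d, substrate, mono adduct and other mono adduct leave 67.1% of the substrate charged unread, while the coupling partner was charged at 45.0% of the substrate. The partner cost, the coupling partner consumed per unit of unread substrate, is therefore capped for that run, since no more partner can be used than was charged: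

partner cost = (partner charged − mono adduct − other mono adduct) / unread substrate = 0.636

Bis adduct holds two partners per substrate, so in Tuesday's run it makes up at most 31.8% of the unread material.

This reckoning then turns to the flask, where the partner stands at 90.0% of the substrate. At Tuesday's cost, consuming the whole substrate would take 63.6%, which is less than the charge, so substrate should fall low. The weak link is carrying that cost over unchanged, because the flask has twice Tuesday's partner per substrate. Reforged, the estimate lets the spare partner go to bis adduct and leaves mono adduct at Tuesday's level, which gives a ceiling of 43.8% for bis adduct.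

The forecast gives substrate 2%, mono adduct 4.5%, other mono adduct 0.5% and bis adduct 93%, reasoning “if the unaccounted material is bis adduct”. Its bis adduct stands above this ceiling.

The flask gives substrate 5.62%, mono adduct 9.60%, other mono adduct 0.293% and bis adduct 21.0%.

    mono adduct ⇌ isomer of the product (K = 1.60, k = 1.20 × 10⁻⁶ s⁻¹)
    substrate + coupling partner → mono adduct (k = 5.30 × 10⁻⁵ L mol⁻¹ s⁻¹)
    substrate + coupling partner → other mono adduct (k = 1.70 × 10⁻⁶ L mol⁻¹ s⁻¹)
    coupling partner + mono adduct → bis adduct (k = 2.80 × 10⁻⁵ L mol⁻¹ s⁻¹)
    coupling partner + other mono adduct → bis adduct (k = 1.60 × 10⁻⁴ L mol⁻¹ s⁻¹)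
    substrate + mono adduct → side product (k = 1.20 × 10⁻⁵ L mol⁻¹ s⁻¹)

In the flask the side product, unread until now, stands at 50.7%, each unit counting as two substrates, and the coupling partner, the limiting reagent, is down to 0.0120% of its own charge. The partner cost of the flask comes to 0.948. In the neighbour charged with 1.2 M of coupling partner, 0.749% of the partner's own charge remains, bis adduct reaches 59.1%, and the partner cost is 1.55.

Readings and results are calculated for an exercise; the scatter is artificial.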